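**Retrosynthetic overview**

1. Feature and starting materials: ring B of the target (C5–C10, with C12 on C8, the C7=C8 alkene, oxygen on C9 and the C5 stereocentre beside the gem-dimethyl carbon C4) is (R)-carvone (1); acrolein (2) supplies C1–C3 and (2E,4E,6E)-octa-2,4,6-trienoic acid (3) the side chain.
2. Last disconnections: C11 acid from a 2-(trimethylsilyl)ethyl ester, C12 aldehyde from the C8 methyl (SeO2), C6 ester from the 6α-alcohol and 3.
3. C6–O and C9–O (cis, both α) are cut together: singlet-oxygen [4+2] on the α-face of a C6=C7–C8=C9 diene ester, which comes from the C9 ketone by dienyl triflate formation and carbonylation (this brings C11).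
4. Ring A (C1–C5, C10) is cut at C3–C4: hydrogen-atom-transfer radical 6-endo cyclisation of the isopropenyl group onto a C10 acryloyl group, after which the C1 carbonyl is removed.
5. C10 is made quaternary on carvone by methylation, then aldol addition to 2 anti to the isopropenyl group and oxidation; ring order: ring B from the chiral pool, ring A in step 4.

Key step: step 4

Remark: drimane numbering is used for every compound (ring A = C1–C5 and C10; ring B = C5–C10; C11 on C9, C12 on C8; in carvone C9 is the carbonyl carbon and C10 the α′-CH2). The target SMILES is read as 5α-H, 10β-CH3, 9α-OH, 9β-CO2H and 6α-acyloxy (5S,6S,9S,10S), so the oxygens on C6 and C9 are cis. The γ-oxo acid is written in its open aldehyde–acid form, and LiN(iPr)2 is taken as a commercial solution.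

**Route**

Step 1
Reactants: 1 (R)-(−)-carvone
Product: 5 C10-methylcarvone (both C10 epimers), via lithium enolate 4 (not isolated)
Conditions: LiN(iPr)2, THF, −78 °C; MeI, −78 to −20 °C
Reagents that add atoms: iodomethane CI
Why: Kinetic α′-deprotonation of the enone gives the cross-conjugated enolate, which is C-methylated (enolate alkylation); the C10 epimer mixture is harmless because step 2 makes C10 planar again.

Step 2
Reactants: 5 C10-methylcarvone; 2 acrolein
Product: 7 C10-(1-hydroxyprop-2-enyl)-C10-methylcarvone (hydroxyallyl group anti to isopropenyl; both carbinol epimers), via lithium enolate 6 (not isolated)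
Conditions: LiN(iPr)2, THF, −78 to −30 °C; 2, −78 °C; AcOH quench at −78 °C
Reagents that add atoms: none
Why: A second kinetic α′-deprotonation gives the tetrasubstituted enolate, and its aldol 1,2-addition to the non-enolisable aldehyde should occur on the face anti to the neighbouring isopropenyl group on C5, which sets C10 (methyl β, C1 branch α); the carbinol centre is removed in step 3.

Step 3
Reactants: 7 C10-(1-hydroxyprop-2-enyl)-C10-methylcarvone
Product: 8 C10-acryloyl-C10-methylcarvone (acryloyl anti to isopropenyl)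
Conditions: Dess–Martin periodinane, NaHCO3, CH2Cl2, 0 °C to rt
Reagents that add atoms: none
Why: Dess–Martin oxidation of the secondary allylic alcohol under buffered, non-basic conditions should give the vinyl ketone without retro-aldol cleavage, and the quaternary C10 cannot epimerise.

Step 4
Reactants: 8 C10-acryloyl-C10-methylcarvone
Product: 9 11-nor-drim-7-ene-1,9-dione (trans-fused; 5α-H, 10β-CH3)
Conditions: Fe(acac)3 (30 mol %), PhSiH3 (2.5 equiv, slow addition), EtOH/(CH2OH)2 5:1, 0.02 M, 60 °C
Reagents that add atoms: none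
Why: Fe(acac)3 (trivalent iron) and PhSiH3 in ethanol generate an iron hydride that transfers a hydrogen atom to the CH2 terminus of the electron-rich 1,1-disubstituted isopropenyl alkene, which makes that CH2 the second C4 methyl and leaves a nucleophilic tertiary radical at C4. This radical adds to the terminal carbon C3 of the acryloyl group (6-endo-trig, polarity-matched), which forms the C3–C4 bond and closes ring A; the C2 α-keto radical is then reduced by divalent iron to the enolate and protonated by ethanol. The closest known reaction type is the iron-hydride hydrogen-atom-transfer reductive olefin coupling, a Giese addition, used here intramolecularly. No new stereocentre arises (C4 carries two methyls, C2 and C3 are CH2), and the trans ring fusion is dictated by the preset C5 and C10 centres, whose C4 and C1 branches are trans on ring B and can only be bridged diequatorially. The step needs hydrogen-atom transfer to the isopropenyl alkene in preference to the C7=C8 enone and the vinyl ketone; this is secured because the iron hydride reacts fastest with electron-rich alkenes that give tertiary radicals and because addition at C2 (5-exo) is polarity-mismatched, while dilution and slow silane addition limit simple reduction of the vinyl ketone.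

Step 5
Reactants: 9 11-nor-drim-7-ene-1,9-dione
Product: 10 C1 mono-tosylhydrazone of 9
Conditions: TsNHNH2 (1.1 equiv), PPTS (cat.), EtOH, 50 °C
Reagents that add atoms: 4-methylbenzenesulfonohydrazide Cc1ccc(cc1)S(=O)(=O)NN
Why: Hydrazone condensation should take place at the saturated C1 ketone, which is more electrophilic and less shielded than the conjugated C9 carbonyl flanked by quaternary C10 and the substituted C8.

Step 6
Reactants: 10 C1 mono-tosylhydrazone of 9
Product: 13 11-nor-drim-7-en-9-one, via N-boryl tosylhydrazine 11 (not isolated), via alkyl diazene 12 (not isolated)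
Conditions: catecholborane, CHCl3, 0 °C to rt; NaOAc·3H2O, reflux
Reagents that add atoms: none
Why: Hydride transfer from catecholborane to the C=N carbon, acetate-induced loss of sulfinate and extrusion of N2 from the diazene leave CH2 at C1 (a mild Wolff–Kishner-type tosylhydrazone reduction), while the hindered conjugated C9 ketone is not reduced by catecholborane at room temperature.

Step 7
Reactants: 13 11-nor-drim-7-en-9-one
Product: 14 11-nor-drima-6,8-dien-9-yl trifluoromethanesulfonate
Conditions: Tf2O, 2,6-di-tert-butyl-4-methylpyridine, CH2Cl2, 0 °C to rt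
Reagents that add atoms: trifluoromethanesulfonic anhydride O=S(=O)(OS(=O)(=O)C(F)(F)F)C(F)(F)F
Why: O-Triflation of the enone and loss of its only vinylogous proton (C6–H) give the linear dienyl triflate (dienol triflate formation); with C10 quaternary no other regioisomer can form and C5 is untouched.

Step 8
Reactants: 14 11-nor-drima-6,8-dien-9-yl trifluoromethanesulfonate
Product: 15 2-(trimethylsilyl)ethyl drima-6,8-dien-11-oate
Conditions: Pd(OAc)2 (10 mol %), dppp, Et3N, CO (1 atm), Me3SiCH2CH2OH, DMF, 70 °C
Reagents that add atoms: carbon monoxide [C-]#[O+]; 2-(trimethylsilyl)ethanol C[Si](C)(C)CCO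
Why: Oxidative addition of zerovalent palladium (formed in situ) into the C9–OTf bond, CO insertion and alcoholysis of the acyl-palladium (alkoxycarbonylation of an enol triflate) attach C11 at the acid oxidation level as a fluoride-labile ester.

Step 9
Reactants: 15 2-(trimethylsilyl)ethyl drima-6,8-dien-11-oate
Product: 16 2-(trimethylsilyl)ethyl 6α,9α-epidioxydrim-7-en-11-oate
Conditions: O2, tetraphenylporphyrin (cat.), visible light, CH2Cl2, −20 °C
Reagents that add atoms: dioxygen O=O
Why: Suprafacial [4+2] cycloaddition of singlet oxygen to the s-cis-locked ring B diene should occur on the α-face, anti to the axial C10 and 4β methyl groups (as with sterol 5,7-dienes), which sets C6 (O α) and C9 (O α, C11 β) together and places the alkene at C7=C8.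

Step 10
Reactants: 16 2-(trimethylsilyl)ethyl 6α,9α-epidioxydrim-7-en-11-oate
Product: 17 2-(trimethylsilyl)ethyl 6α,9α-dihydroxydrim-7-en-11-oate
Conditions: Zn dust, AcOH, CH2Cl2, 0 °C to rt
Reagents that add atoms: none
Why: Reductive cleavage of the O–O bond leaves both C–O bonds and hence both configurations intact, and the acidic medium avoids the base-induced Kornblum–DeLaMare rearrangement to a C6 ketone.

Step 11
Reactants: 17 2-(trimethylsilyl)ethyl 6α,9α-dihydroxydrim-7-en-11-oate; 3 (2E,4E,6E)-octa-2,4,6-trienoic acid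
Product: 19 2-(trimethylsilyl)ethyl 9α-hydroxy-6α-[(2E,4E,6E)-octa-2,4,6-trienoyloxy]drim-7-en-11-oate, via mixed anhydride 18 (not isolated)
Conditions: 3, 2,4,6-Cl3C6H2COCl, Et3N, toluene, rt; then 17, DMAP, rt to 40 °C
Reagents that add atoms: none
Why: Yamaguchi esterification acylates the secondary equatorial 6α-hydroxyl with retention at C6, while the tertiary 9α-hydroxyl next to two quaternary carbons does not react.

Step 12
Reactants: 19 2-(trimethylsilyl)ethyl 9α-hydroxy-6α-[(2E,4E,6E)-octa-2,4,6-trienoyloxy]drim-7-en-11-oate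
Product: 21 2-(trimethylsilyl)ethyl 9α-hydroxy-12-oxo-6α-[(2E,4E,6E)-octa-2,4,6-trienoyloxy]drim-7-en-11-oate, via C12 allylic alcohol 20 (not isolated)
Conditions: SeO2 (2 equiv), 1,4-dioxane, 80 °C
Reagents that add atoms: selenium dioxide O=[Se]=O
Why: Riley allylic oxidation (ene reaction, then [2,3]-sigmatropic shift) acts at the more substituted alkene terminus C8, whose only allylic hydrogens are on C12, and the primary allylic alcohol is oxidised on to the enal in the same flask; the ester-conjugated triene is a poor ene partner for the electrophilic selenium reagent.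

Step 13
Reactants: 21 2-(trimethylsilyl)ethyl 9α-hydroxy-12-oxo-6α-[(2E,4E,6E)-octa-2,4,6-trienoyloxy]drim-7-en-11-oate
Product: 22 (5S,6S,9S,10S)-9-hydroxy-12-oxo-6-[(2E,4E,6E)-octa-2,4,6-trienoyloxy]drim-7-en-11-oic acid (target)
Conditions: Bu4NF, AcOH (1:1), THF, 0 °C to rt; pH 4 buffer work-up
Reagents that add atoms: none
Why: Fluoride attacks silicon and the ester fragments (β-elimination) to ethene, Me3SiF and the carboxylate, remote from the hindered C11 carbonyl, so the trienoate, the enal and all four stereocentres should be untouched under the buffered conditions.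

**Compound list**

1 | (R)-(−)-carvone | C1C=C(C)C(=O)C[C@@H]1C(C)=C | starting material
2 | acrolein | C=CC=O | starting material
3 | (2E,4E,6E)-octa-2,4,6-trienoic acid | C/C=C/C=C/C=C/C(=O)O | starting material
4 | lithium enolate of carvone (O–C9=C10) | C1C=C(C)C(O[Li])=C[C@@H]1C(C)=C | intermediate
5 | C10-methylcarvone (both C10 epimers) | C1C=C(C)C(=O)C(C)[C@@H]1C(C)=C | intermediate
6 | lithium enolate of 5 (O–C9=C10, tetrasubstituted) | C1C=C(C)C(O[Li])=C(C)[C@@H]1C(C)=C | intermediate
7 | C10-(1-hydroxyprop-2-enyl)-C10-methylcarvone (hydroxyallyl anti to isopropenyl; both carbinol epimers) | C1C=C(C)C(=O)[C@@](C)(C(O)C=C)[C@@H]1C(C)=C | intermediate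
8 | C10-acryloyl-C10-methylcarvone (acryloyl anti to isopropenyl) | C1C=C(C)C(=O)[C@@](C)(C(=O)C=C)[C@@H]1C(C)=C | intermediate
9 | 11-nor-drim-7-ene-1,9-dione (trans-fused; 5α-H, 10β-CH3) | C1C=C(C)C(=O)[C@@]2(C)C(=O)CCC(C)(C)[C@H]12 | intermediate
10 | C1 mono-tosylhydrazone of 9 | C1C=C(C)C(=O)[C@@]2(C)C(=NNS(=O)(=O)c3ccc(C)cc3)CCC(C)(C)[C@H]12 | intermediate
11 | N-boryl tosylhydrazine at C1 (catecholboryl on the C1-bound nitrogen) | C1C=C(C)C(=O)[C@@]2(C)C(N(NS(=O)(=O)c3ccc(C)cc3)B3Oc4ccccc4O3)CCC(C)(C)[C@H]12 | intermediate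
12 | C1 alkyl diazene | C1C=C(C)C(=O)[C@@]2(C)C(N=N)CCC(C)(C)[C@H]12 | intermediate
13 | 11-nor-drim-7-en-9-one (5α-H, 10β-CH3) | C1C=C(C)C(=O)[C@@]2(C)CCCC(C)(C)[C@H]12 | intermediate
14 | 11-nor-drima-6,8-dien-9-yl trifluoromethanesulfonate | C1=CC(C)=C(OS(=O)(=O)C(F)(F)F)[C@@]2(C)CCCC(C)(C)[C@H]12 | intermediate
15 | 2-(trimethylsilyl)ethyl drima-6,8-dien-11-oate | C1=CC(C)=C(C(=O)OCC[Si](C)(C)C)[C@@]2(C)CCCC(C)(C)[C@H]12 | intermediate
16 | 2-(trimethylsilyl)ethyl 6α,9α-epidioxydrim-7-en-11-oate | O3[C@H]1C=C(C)[C@](O3)(C(=O)OCC[Si](C)(C)C)[C@@]2(C)CCCC(C)(C)[C@H]12 | intermediate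
17 | 2-(trimethylsilyl)ethyl 6α,9α-dihydroxydrim-7-en-11-oate | O[C@H]1C=C(C)[C@](O)(C(=O)OCC[Si](C)(C)C)[C@@]2(C)CCCC(C)(C)[C@H]12 | intermediate
18 | (2E,4E,6E)-octa-2,4,6-trienoic 2,4,6-trichlorobenzoic anhydride | C/C=C/C=C/C=C/C(=O)OC(=O)c1c(Cl)cc(Cl)cc1Cl | intermediate
19 | 2-(trimethylsilyl)ethyl 9α-hydroxy-6α-[(2E,4E,6E)-octa-2,4,6-trienoyloxy]drim-7-en-11-oate | C/C=C/C=C/C=C/C(=O)O[C@H]1C=C(C)[C@](O)(C(=O)OCC[Si](C)(C)C)[C@@]2(C)CCCC(C)(C)[C@H]12 | intermediate
20 | 2-(trimethylsilyl)ethyl 9α,12-dihydroxy-6α-[(2E,4E,6E)-octa-2,4,6-trienoyloxy]drim-7-en-11-oate | C/C=C/C=C/C=C/C(=O)O[C@H]1C=C(CO)[C@](O)(C(=O)OCC[Si](C)(C)C)[C@@]2(C)CCCC(C)(C)[C@H]12 | intermediate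
21 | 2-(trimethylsilyl)ethyl 9α-hydroxy-12-oxo-6α-[(2E,4E,6E)-octa-2,4,6-trienoyloxy]drim-7-en-11-oate | C/C=C/C=C/C=C/C(=O)O[C@H]1C=C(C=O)[C@](O)(C(=O)OCC[Si](C)(C)C)[C@@]2(C)CCCC(C)(C)[C@H]12 | intermediate
22 | (5S,6S,9S,10S)-9-hydroxy-12-oxo-6-[(2E,4E,6E)-octa-2,4,6-trienoyloxy]drim-7-en-11-oic acid (CNP0234478.2) | C/C=C/C=C/C=C/C(=O)O[C@H]1C=C(C=O)[C@](O)(C(=O)O)[C@@]2(C)CCCC(C)(C)[C@H]12 | target

**Step count and risks**

Total step count: 13. Longest linear sequence: 13 steps (1 to 22); 2 enters at step 2 and 3 at step 11.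

Three steps most likely to fail:

Step 4. The vinyl ketone may be reduced or oligomerised by the iron hydride before the C4 radical is formed, or hydrogen-atom transfer may not discriminate between the three alkenes. The fallback sets out from 8 and makes the same tertiary radical by halogen abstraction. HBr (33 % in AcOH), CH2Cl2, 0 °C should add in the Markovnikov sense to the isopropenyl group and 1,4 to the vinyl ketone to give the C4,C3-dibromide F1. Et3N, CH2Cl2, 0 °C then eliminates only the β-bromo ketone (and reverses any hydrobromination of the ring enone) to give the C4 tertiary bromide F2 with the acryloyl group restored. Bu3SnH, AIBN, benzene, 80 °C under slow addition and high dilution then gives the C4 radical, which closes 6-endo onto C3 and returns to the route at 9.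

Step 6. Hydride delivery to the neopentyl-type C1 hydrazone carbon next to quaternary C10 may be too slow, or reduction may spill over to the C9 carbonyl. The fallback sets out from 9 and replaces steps 5 and 6. KN(SiMe3)2, THF, −78 °C, then PhNTf2 enolises the only α-CH2 (C2) and gives the C1 enol triflate F3. Pd(OAc)2, PPh3, Bu3N, HCO2H, DMF, 60 °C reduces it to the 1,7-diene ketone F4 (11-nor-drima-1,7-dien-9-one). H2 with RhCl(PPh3)3 in benzene then saturates the disubstituted C1=C2 alkene in preference to the trisubstituted enone alkene and comes back to the route at 13.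

Step 12. Chemoselectivity may be lost through competing allylic oxidation of the terminal methyl of the trienoate, or the deactivated ring alkene may react too slowly. The fallback sets out from 17 and oxidises C12 before the side chain is attached. TBSCl, imidazole, DMF gives the 6-O-tert-butyldimethylsilyl ether F5. SeO2, 1,4-dioxane, 80 °C gives the silyl-protected C12 enal F6. HF·pyridine, THF/pyridine, 0 °C frees the 6α-hydroxy enal F7. Yamaguchi esterification of F7 with 3 (through 18, as in step 11) then comes back to the route at 21.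

**Further compounds**

F1 | step 4 | C10-(3-bromopropanoyl)-C10-methylcarvone hydrobromide (tertiary bromide at C4) | C1C=C(C)C(=O)[C@@](C)(C(=O)CCBr)[C@@H]1C(C)(C)Br
F2 | step 4 | C10-acryloyl-C10-methylcarvone hydrobromide (tertiary bromide at C4) | C1C=C(C)C(=O)[C@@](C)(C(=O)C=C)[C@@H]1C(C)(C)Br
F3 | step 6 | 9-oxo-11-nor-drima-1,7-dien-1-yl trifluoromethanesulfonate | C1C=C(C)C(=O)[C@@]2(C)C(OS(=O)(=O)C(F)(F)F)=CCC(C)(C)[C@H]12
F4 | step 6 | 11-nor-drima-1,7-dien-9-one | C1C=C(C)C(=O)[C@@]2(C)C=CCC(C)(C)[C@H]12
F5 | step 12 | 2-(trimethylsilyl)ethyl 6α-(tert-butyldimethylsilyloxy)-9α-hydroxydrim-7-en-11-oate | CC(C)(C)[Si](C)(C)O[C@H]1C=C(C)[C@](O)(C(=O)OCC[Si](C)(C)C)[C@@]2(C)CCCC(C)(C)[C@H]12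
F6 | step 12 | 2-(trimethylsilyl)ethyl 6α-(tert-butyldimethylsilyloxy)-9α-hydroxy-12-oxodrim-7-en-11-oate | CC(C)(C)[Si](C)(C)O[C@H]1C=C(C=O)[C@](O)(C(=O)OCC[Si](C)(C)C)[C@@]2(C)CCCC(C)(C)[C@H]12
F7 | step 12 | 2-(trimethylsilyl)ethyl 6α,9α-dihydroxy-12-oxodrim-7-en-11-oate | O[C@H]1C=C(C=O)[C@](O)(C(=O)OCC[Si](C)(C)C)[C@@]2(C)CCCC(C)(C)[C@H]12
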